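Each Q made costs an X and a J, so I asked how fast X falls in Thursday's flask, where J is charged at 550 mM, more than its 150 mM of X, and the decay should be close to pseudo-first-order. I reckoned in a time constant: the run time divided by the natural logarithm of charge over last reading.

| setting | Saturday's | Monday's | Sunday's | Friday's | Thursday's |
|---|---|---|---|---|---|
| X | 150 mM | 150 mM | 150 mM | 220 mM | 150 mM |
| J | 120 mM | 240 mM | 120 mM | 120 mM | 550 mM |
| G | 7.50 mM | 7.50 mM | 7.50 mM | 7.50 mM | 7.50 mM |
| Q |  |  | 75.0 mM |  |  |
| time |  |  |  |  | 110 min |

- Saturday's run (time / min: [X] / mM): 22: 113.8; 44: 90.2; 66: 68.9; 88: 55.1; 110: 47.2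
- Monday's run (time / min: [X] / mM): 22: 106.2; 44: 72.8; 66: 49.7; 88: 37.6; 110: 25.8
- Sunday's run (time / min: [X] / mM): 22: 115.6; 44: 89.8; 66: 68.8; 88: 55.2; 110: 43.3
- Friday's run (time / min: [X] / mM): 22: 169.0; 44: 134.0; 66: 109.5; 88: 89.0; 110: 74.0

(standard deviation of a reading: 2 mM)

- order of the initial rate in [X], near the charge of the Saturday's run, the rate being that where two percent of its X are Q (one fixed amount of Q, the same in the runs compared)
- order of the initial rate in [J], near the charge of the Saturday's run, the rate being that where two percent of its X are Q
- X in the Thursday's run at 110 min, as a share of the X charged
- which of these the readings show (two substrates go astray together / the substrate pairs with itself / the product binds the second partner / the catalyst dies by itself)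

- Overall: X + J -> Q, with G as catalyst.
- Constant volume, constant temperature.
- What is held in complexes is read along with the free species.
- "The second partner" is J.
- An order is taken over about fifteen percent of the charge, up and down.

The X gone from Friday's flask by its last reading came to 146 mM, more than its 120 mM of J, so I took some X to go astray without J, two together. Sunday's flask, with Q charged, read 68.8 mM at 66 min against Saturday's 68.9 mM, so I set product binding aside.

I solved both ends and joined them: with J plentiful, a time that does not depend on J; with J poor, a time inverse to J; and the two added.

time constant = floor + constant / mean J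

Saturday's flask: 95.1 min at a mean J of 68.6 mM

Monday's flask: 62.5 min at a mean J of 178 mM

Here I counted each X lost as a J lost. The part of the time constant left when the J term is taken off, the floor, read 42.0 min. With the whole X charge counted as lost, Thursday's mean J was 475 mM, which gave 49.7 min, the floor being 84.5% of it.

G stood at 7.50 mM in each flask, so it needed no value. Raising Monday's last reading by 2 mM moved Thursday's share by 1.9 percentage points, more than the same change in Saturday's last reading did. So of those two readings, Monday's last reading was the one to know well.

Thursday's X at 110 min:

share = exp(−time / time constant) = 10.9%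

The forecast gave 13.7%, above my share, with orders 0.52 in X and 0.4 in J and the verdict two substrates go astray together, from “stepwise integration with J about 450 gives X ≈ 20 mM”.

Thursday's flask gave 10.6%, with orders 0.50 and 0.58 and the verdict two substrates go astray together.

    G + X ⇌ GX (2.928 M⁻¹ min⁻¹, 0.04992 min⁻¹)
    GX + J → Q + G (2.910 M⁻¹ min⁻¹)
    2 X → Ky (0.01332 M⁻¹ min⁻¹)

That share is a time constant of 48.9 min, and taking off my J term for Thursday's flask leaves 41.2 min, beside the floor of 42.0 min. Monday's flask had made 75.0 mM of Q at 56.9 min. Its time constant, the floor plus 20.5 min for its J, puts the X lost from Monday's flask by then at about 89.7 mM, which leaves an estimated 14.7 mM of X gone astray into Ky.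

The data were generated by integration on assumed constants; noise was put on by code.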